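The route rests on cutting C8–C9 and C11–C12. In the bicyclo[3.2.1]octene the six-membered ring C8–C14–C15–C16–C12–C13 carries oxygen at C13 and C16, 1,3 to each other: a reduced resorcinol whose carbons C8 and C12 hold the C9–C11 bridge. The precursor is therefore a 4-alkyl-3-methoxyphenol joined through C6–C7 to ring A, whose C10 bears a benzyl enol ether (C9=C11). Two-electron oxidation of the phenol lets C9 bond to C8 (ring B) and C12 trap the C11 oxocarbenium ion (cyclopentane), giving the tetracyclic enedione with four new stereocentres in one operation. Dehydroabietic acid supplies ring A and its C4, C5 and C10 stereocentres.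

Key step: step 12

Remark: diterpenoid atom numbers are used (C17 acetoxymethyl carbon, C18 hydroxymethyl on C4, C20 methyl on C10); the Wittig step is assumed to give mainly the E enol ether, and any Z isomer is taken to converge at ion 19.

Step 1
Reactants: 1 dehydroabietic acid
Product: 2 dehydroabietinol
Conditions: LiAlH4, THF, 0 °C to reflux; aq. NaOH work-up
Reagents that add atoms: none
Why: Hydride reduction of the carboxylic acid gives the C18 primary alcohol and leaves C4, C5 and C10 untouched.

Step 2
Reactants: 2 dehydroabietinol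
Product: 3 18-O-TBS-dehydroabietinol
Conditions: t-BuMe2SiCl, imidazole, DMF, rt
Reagents that add atoms: tert-butyldimethylsilyl chloride, CC(C)(C)[Si](C)(C)Cl
Why: Silyl ether formation on the primary neopentyl alcohol gives a hindered ether that should survive the oxidative, organometallic and hydride steps ahead.

Step 3
Reactants: 3 18-O-TBS-dehydroabietinol
Product: 4 8,9-seco diacid
Conditions: RuCl3·xH2O (cat.), NaIO4, EtOAc/MeCN/H2O, rt
Reagents that add atoms: sodium periodate, [Na+].[O-]I(=O)(=O)=O; water, O
Why: Oxidative arene degradation by RuO4 generated in situ (ruthenium-catalysed periodate oxidation) cleaves the benzene ring so that only its two fusion carbons survive, C9 as the carboxyl on C10 and C8 as the carboxyl ending the C6–C7 chain, while saturated ring A and its three stereocentres are left alone.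

Step 4
Reactants: 4 8,9-seco diacid
Product: 6 C9 methyl ester C8 acid (half ester), via dimethyl ester 5 (not isolated)
Conditions: Me3SiCHN2, PhMe/MeOH, 0 °C; evaporate; LiOH, THF/MeOH/H2O, rt; 1 M HCl to pH 3, 0 °C
Reagents that add atoms: (trimethylsilyl)diazomethane, C[Si](C)(C)C=[N+]=[N-]; lithium hydroxide, [Li+].[OH-]
Why: Methyl ester formation with the diazoalkane followed by saponification under steric control, in which hydroxide reaches only the unhindered C8 ester while the C9 ester on quaternary C10 is inert at room temperature, differentiates the two carboxyls.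

Step 5
Reactants: 6 C9 methyl ester C8 acid (half ester)
Product: 7 N-acyloxyphthalimide (redox-active ester) of the C8 acid
Conditions: N-hydroxyphthalimide, N,N'-diisopropylcarbodiimide, DMAP (cat.), CH2Cl2, rt
Reagents that add atoms: N-hydroxyphthalimide, O=C1c2ccccc2C(=O)N1O
Why: Carbodiimide (Steglich-type) esterification converts the free C8 acid into the redox-active ester needed for radical decarboxylation.

Step 6
Reactants: 8 4-bromo-3-methoxyphenol
Product: 9 (4-bromo-3-methoxyphenoxy)triisopropylsilane
Conditions: i-Pr3SiCl, imidazole, DMF, rt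
Reagents that add atoms: triisopropylsilyl chloride, CC(C)[Si](Cl)(C(C)C)C(C)C
Why: Silylation of the phenol gives an aryl silyl ether that tolerates halogen–lithium exchange, zinc and hydride reagents and can later be removed by fluoride without acid, which the enol ether would not survive.

Step 7
Reactants: 7 N-acyloxyphthalimide (redox-active ester) of the C8 acid; 9 (4-bromo-3-methoxyphenoxy)triisopropylsilane
Product: 12 C9 methyl ester carrying the aryl ring on C7, via aryllithium 10 (not isolated), via arylzinc chloride 11 (not isolated)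
Conditions: 9, n-BuLi, THF, −78 °C; ZnCl2, −78 °C to rt; then 7, NiCl2·(MeOCH2CH2OMe) (20 mol %), 4,4'-di-tert-butyl-2,2'-bipyridine (40 mol %), THF/DMF, rt; aq. HCl work-up
Reagents that add atoms: none
Why: Nickel-catalysed decarboxylative Negishi-type arylation, in which electron transfer from low-valent nickel to the phthalimide ester releases CO2 and the primary C7 radical that is captured at nickel and coupled with the aryl group, forms the C7–C8 bond at a non-stereogenic carbon and leaves the hindered C9 ester alone.

Step 8
Reactants: 12 C9 methyl ester carrying the aryl ring on C7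
Product: 13 C9 neopentyl alcohol
Conditions: LiAlH4, THF, 0 °C to rt; aq. NaOH work-up
Reagents that add atoms: none
Why: Hydride reduction of the hindered ester gives the neopentyl alcohol, both silyl ethers and the anisole being inert to LiAlH4 at this temperature.

Step 9
Reactants: 13 C9 neopentyl alcohol
Product: 14 C9 aldehyde
Conditions: Dess–Martin periodinane, CH2Cl2, rt
Reagents that add atoms: none
Why: Periodinane (Dess–Martin) oxidation of the primary alcohol gives an aldehyde that has no α-hydrogen and therefore cannot enolise or epimerise.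

Step 10
Reactants: 14 C9 aldehyde; 15 (benzyloxymethyl)triphenylphosphonium chloride
Product: 17 (E)-benzyl enol ether aryl silyl ether, via phosphorus ylide 16 (not isolated)
Conditions: 15, KN(SiMe3)2, THF, 0 °C; then 14, 0 to 50 °C
Reagents that add atoms: none
Why: Wittig alkoxymethylenation of the non-enolisable neopentyl aldehyde installs C11 as a benzyl enol ether, the E isomer being favoured because the Z isomer would press the benzyloxy group against quaternary C10.

Step 11
Reactants: 17 (E)-benzyl enol ether aryl silyl ether
Product: 18 ring-A phenol enol ether (key-step precursor)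
Conditions: Bu4NF (1.05 equiv), THF, 0 °C; aq. NH4Cl
Reagents that add atoms: none
Why: Fluoride desilylation under non-acidic conditions cleaves the aryl O–Si bond (phenoxide leaving group) much faster than the neopentyl alkyl TBS ether and spares the acid-labile enol ether, so the free phenol is released only just before the oxidation.

Step 12
Reactants: 18 ring-A phenol enol ether (key-step precursor)
Product: 20 tetracyclic bicyclo[3.2.1]octenedione, via spirodienone oxocarbenium ion 19 (not isolated)
Conditions: PhI(OAc)2 (1.1 equiv), (CF3)2CHOH/CH2Cl2, −40 to 0 °C; aq. NaHCO3 work-up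
Reagents that add atoms: none
Why: Proposed new method: ligand exchange of the phenol at trivalent iodine and loss of PhI give a phenoxonium ion whose para carbon C8 is attacked by the enol-ether carbon C9 (6-exo-trig spirocyclisation, ring B), the oxocarbenium ion 19 is then trapped at C11 by C12, the α-carbon of the new β-methoxy enone (5-exo-trig Prins-type closure of the cyclopentane C8–C9–C11–C12–C13), and acetate removes the methyl group from the C13 oxocarbenium ion to leave the C13 ketone beside the C16 enone. The closest known reaction is the cationic (5+2) cycloaddition of oxidised methoxyphenols with electron-rich alkenes, which gives bicyclo[3.2.1]octenediones by bonding at the two carbons ortho to the phenol oxygen; attack at a para carbon that carries the tether is the untested part, although oxidative para-spirocyclisation of phenols by tethered π-nucleophiles is itself established. C9 is set by a chair-like ring-B transition state with the C11 arm equatorial (9α-H), C8 by which arene edge lies on the β face, since only with the methoxy-bearing C13 edge there does the C9=C11 π bond run parallel to the C8···C12 axis of the cation so that both bonds form in a cis-fused array with C10 exo, C12 by the fact that it can reach C11 only on that face, and C11 by the oxocarbenium rotamer that keeps the benzyloxy group endo, away from quaternary C10 and cis to H9. The step needs para rather than ortho attack (secured by the tether, which allows only a six-membered ring at C8), oxidation of the phenol before the enol ether (secured by the O–I bond that only the free phenol can form) and the β orientation of the C13 edge (secured only by the alignment just described, because the C10 methyl group sterically prefers the smaller C14 edge, which makes this the main risk). Either alkene geometry of 18 leads to the same ion 19.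

Step 13
Reactants: 20 tetracyclic bicyclo[3.2.1]octenedione
Product: 21 C13 alcohol enone
Conditions: NaBH4, CH2Cl2/MeOH, −78 °C
Reagents that add atoms: none
Why: Chemoselective borohydride reduction takes the strained, non-conjugated bridge ketone C13 in preference to the C16 enone, and hydride arrives over the flat C14=C15–C16 bridge because the opposite face is closed by C10 and its methyl group, which places the new hydroxyl syn to the C9–C11 bridge as the target requires.

Step 14
Reactants: 21 C13 alcohol enone
Product: 22 C13,C18 bis-silyl ether enone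
Conditions: t-BuMe2SiOTf, 2,6-lutidine, CH2Cl2, −78 to 0 °C
Reagents that add atoms: tert-butyldimethylsilyl trifluoromethanesulfonate, CC(C)(C)[Si](C)(C)OS(=O)(=O)C(F)(F)F
Why: Silylation with the silyl triflate masks the hindered C13 hydroxyl for the dehydration and ylide steps and blocks retro-aldol cleavage of the β-hydroxy ketone, while the enone cannot form a silyl dienol ether because C12 is a bridgehead and C8 is quaternary.

Step 15
Reactants: 22 C13,C18 bis-silyl ether enone
Product: 23 C11 alcohol C16 ketone
Conditions: H2 (1 atm), Pd(OH)2/C, EtOAc, rt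
Reagents that add atoms: none
Why: Heterogeneous catalytic hydrogenation saturates C14=C15 and hydrogenolyses the C11 benzyl ether in one operation without creating a stereocentre, so the C11 hydroxyl appears only after the C13/C16 1,3-diketone, which would invite retro-aldol ring opening, has gone.

Step 16
Reactants: 23 C11 alcohol C16 ketone
Product: 24 C9(11)-alkene C16 ketone
Conditions: Burgess reagent (MeO2CN−SO2N+Et3), PhMe, 70 °C
Reagents that add atoms: none
Why: Dehydration by thermal syn elimination of the sulfamate ester (Ei) uses H9, which is held eclipsed and cis to the endo C11 oxygen, while loss toward C12 is excluded because it would give a bridgehead alkene, so only the C9=C11 double bond can form.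

Step 17
Reactants: 24 C9(11)-alkene C16 ketone
Product: 25 16,17-epoxide
Conditions: Me3SI, KN(SiMe3)2, THF, −10 to 0 °C
Reagents that add atoms: trimethylsulfonium iodide, C[S+](C)C.[I-]
Why: Corey–Chaykovsky epoxidation, in which the unstabilised sulfonium ylide adds irreversibly to the C16 carbonyl along the axial trajectory on the face of the six-membered ring that carries H13 and lies opposite the C9=C11 bridge, leaves C17 axial and the oxygen equatorial, which is the C16 configuration of the target.

Step 18
Reactants: 25 16,17-epoxide
Product: 26 17-acetate 16-alcohol bis-silyl ether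
Conditions: CsOAc, AcOH (1.5 equiv), DMF, 90 °C
Reagents that add atoms: caesium acetate, [Cs+].CC(=O)[O-]
Why: SN2 opening of the 2,2-disubstituted epoxide by acetate at the unsubstituted carbon C17 under buffered, non-ionising conditions leaves the C16–O bond and hence the C16 configuration untouched.

Step 19
Reactants: 26 17-acetate 16-alcohol bis-silyl ether
Product: 27 botryotin E
Conditions: HF·pyridine, THF/pyridine, 0 °C to rt
Reagents that add atoms: none
Why: Desilylation with buffered hydrogen fluoride frees C13–OH and C18–OH at once and is not basic enough to cleave or shift the C17 acetate.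

Compound list

1 | dehydroabietic acid (abieta-8,11,13-trien-18-oic acid; 4α-CO2H, 5α-H, 10β-CH3) | CC(C)c1ccc2c(c1)CC[C@H]1[C@](C)(C(=O)O)CCC[C@]21C | starting material
2 | dehydroabietinol (abieta-8,11,13-trien-18-ol; configuration of 1) | CC(C)c1ccc2c(c1)CC[C@H]1[C@](C)(CO)CCC[C@]21C | intermediate
3 | 18-O-TBS-dehydroabietinol | CC(C)c1ccc2c(c1)CC[C@H]1[C@](C)(CO[Si](C)(C)C(C)(C)C)CCC[C@]21C | intermediate
4 | 8,9-seco diacid: ring A with C9 carboxyl and β-methyl on C10, CH2CH2CO2H (C6, C7, C8) on C5 (α-H), β-methyl and α-CH2OTBS on C4 | OC(=O)[C@@]1(C)CCC[C@@](C)(CO[Si](C)(C)C(C)(C)C)[C@@H]1CCC(=O)O | intermediate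
5 | dimethyl ester of 4 | COC(=O)[C@@]1(C)CCC[C@@](C)(CO[Si](C)(C)C(C)(C)C)[C@@H]1CCC(=O)OC | intermediate
6 | C9 methyl ester C8 acid (half ester) | COC(=O)[C@@]1(C)CCC[C@@](C)(CO[Si](C)(C)C(C)(C)C)[C@@H]1CCC(=O)O | intermediate
7 | N-acyloxyphthalimide (redox-active ester) of the C8 acid | COC(=O)[C@@]1(C)CCC[C@@](C)(CO[Si](C)(C)C(C)(C)C)[C@@H]1CCC(=O)ON2C(=O)c3ccccc3C2=O | intermediate
8 | 4-bromo-3-methoxyphenol | Oc1ccc(Br)c(OC)c1 | starting material
9 | (4-bromo-3-methoxyphenoxy)triisopropylsilane | COc1cc(O[Si](C(C)C)(C(C)C)C(C)C)ccc1Br | intermediate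
10 | [2-methoxy-4-(triisopropylsilyloxy)phenyl]lithium | [Li]c1ccc(O[Si](C(C)C)(C(C)C)C(C)C)cc1OC | intermediate
11 | [2-methoxy-4-(triisopropylsilyloxy)phenyl]zinc chloride | Cl[Zn]c1ccc(O[Si](C(C)C)(C(C)C)C(C)C)cc1OC | intermediate
12 | C9 methyl ester carrying the 2-methoxy-4-(triisopropylsilyloxy)phenyl ring (new C8) on C7 | COC(=O)[C@@]1(C)CCC[C@@](C)(CO[Si](C)(C)C(C)(C)C)[C@@H]1CCc1ccc(O[Si](C(C)C)(C(C)C)C(C)C)cc1OC | intermediate
13 | C9 neopentyl alcohol (CH2OH on C10) | OC[C@@]1(C)CCC[C@@](C)(CO[Si](C)(C)C(C)(C)C)[C@@H]1CCc1ccc(O[Si](C(C)C)(C(C)C)C(C)C)cc1OC | intermediate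
14 | C9 aldehyde (CHO on C10) | O=C[C@@]1(C)CCC[C@@](C)(CO[Si](C)(C)C(C)(C)C)[C@@H]1CCc1ccc(O[Si](C(C)C)(C(C)C)C(C)C)cc1OC | intermediate
15 | (benzyloxymethyl)triphenylphosphonium chloride | [Cl-].c1ccccc1COC[P+](c1ccccc1)(c1ccccc1)c1ccccc1 | starting material
16 | (benzyloxymethylene)triphenylphosphorane | C(=P(c1ccccc1)(c1ccccc1)c1ccccc1)OCc1ccccc1 | intermediate
17 | (E)-benzyl enol ether (C9=C11) with aryl O-TIPS and C18 O-TBS | c1ccccc1CO/C=C/[C@@]1(C)CCC[C@@](C)(CO[Si](C)(C)C(C)(C)C)[C@@H]1CCc1ccc(O[Si](C(C)C)(C(C)C)C(C)C)cc1OC | intermediate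
18 | ring-A phenol enol ether: (E)-benzyl enol ether on C10, 4-hydroxy-2-methoxyphenyl on C7, C18 O-TBS | c1ccccc1CO/C=C/[C@@]1(C)CCC[C@@](C)(CO[Si](C)(C)C(C)(C)C)[C@@H]1CCc1ccc(O)cc1OC | intermediate
19 | spirodienone oxocarbenium ion (ring B closed; C13 edge β at C8, 9α-H, O-benzyl oxocarbenium at C11) | O=C1C=C[C@@]2(CC[C@H]3[C@](C)(CO[Si](C)(C)C(C)(C)C)CCC[C@]3(C)[C@H]2C=[O+]Cc2ccccc2)C(OC)=C1 | intermediate
20 | tetracyclic bicyclo[3.2.1]oct-14-ene-13,16-dione (C13 bridge β at C8 and syn to C20, 9α-H, 11-OBn endo and cis to H9, C18 O-TBS) | O=C1C=C[C@]23CC[C@H]4[C@](C)(CO[Si](C)(C)C(C)(C)C)CCC[C@]4(C)[C@H]2[C@H](OCc5ccccc5)[C@H]1C3=O | intermediate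
21 | C13 alcohol enone (13-OH syn to the C9–C11 bridge) | O=C1C=C[C@]23CC[C@H]4[C@](C)(CO[Si](C)(C)C(C)(C)C)CCC[C@]4(C)[C@H]2[C@H](OCc5ccccc5)[C@H]1[C@H]3O | intermediate
22 | C13,C18 bis-silyl ether enone | O=C1C=C[C@]23CC[C@H]4[C@](C)(CO[Si](C)(C)C(C)(C)C)CCC[C@]4(C)[C@H]2[C@H](OCc5ccccc5)[C@H]1[C@H]3O[Si](C)(C)C(C)(C)C | intermediate
23 | C11 alcohol C16 ketone (11-OH endo, cis to 9α-H; C14–C15 saturated) | O=C1CC[C@]23CC[C@H]4[C@](C)(CO[Si](C)(C)C(C)(C)C)CCC[C@]4(C)[C@H]2[C@H](O)[C@H]1[C@H]3O[Si](C)(C)C(C)(C)C | intermediate
24 | C9(11)-alkene C16 ketone | O=C1CC[C@]23CC[C@H]4[C@](C)(CO[Si](C)(C)C(C)(C)C)CCC[C@]4(C)C2=C[C@H]1[C@H]3O[Si](C)(C)C(C)(C)C | intermediate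
25 | 16,17-epoxide (C17 axial and syn to H13, epoxide oxygen equatorial) | C1O[C@@]12CC[C@]34CC[C@H]5[C@](C)(CO[Si](C)(C)C(C)(C)C)CCC[C@]5(C)C3=C[C@H]2[C@H]4O[Si](C)(C)C(C)(C)C | intermediate
26 | 17-acetate 16-alcohol, C13,C18 bis-silyl ether | CC(=O)OC[C@@]1(O)CC[C@]23CC[C@H]4[C@](C)(CO[Si](C)(C)C(C)(C)C)CCC[C@]4(C)C2=C[C@H]1[C@H]3O[Si](C)(C)C(C)(C)C | intermediate
27 | botryotin E | CC(=O)OC[C@@]1(O)CC[C@]23CC[C@H]4[C@](C)(CO)CCC[C@]4(C)C2=C[C@H]1[C@H]3O | target

Total step count: 19.
Longest linear sequence: 18 steps (steps 1–5 and 7–19, from 1 to 27); step 6 is a one-step side branch.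

Steps most likely to fail

Step 12 (bears the proposed new method). Ion 19 may be captured by solvent or acetate, or may shed its benzyl group, before C12 closes the five-membered ring, or the two bonds may form on the α face at C8. The fallback uses two known operations and sets out from 18. Oxidation with PhI(OAc)2 in CH2Cl2/(CF3)2CHOH containing an excess of benzyl alcohol is a dearomatising para-spirocyclisation of a phenol by a tethered π-nucleophile in which the alcohol deliberately intercepts the oxocarbenium ion. It should give the spirodienone dibenzyl acetal F1, which can be purified and, if needed, freed from a C8 epimer. Treatment of F1 with Me3SiOTf in CH2Cl2 at −78 °C then ionises the acetal in the absence of competing nucleophiles, and the β-methoxy enone carbon C12 adds to C11 (acetal-initiated Prins/Mukaiyama-type cyclisation). Loss of the O-methyl group on aqueous work-up returns the route to 20.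

Step 16. The sulfamate may ionise and rearrange the strained skeleton instead of eliminating, or may find no syn hydrogen if the C11 oxygen has come out exo. The fallback does not depend on the C11 configuration and sets out from 23. The C16 ketone is masked with 1,2-bis(trimethylsilyloxy)ethane and catalytic Me3SiOTf (CH2Cl2, −78 to −20 °C, then K2CO3/MeOH) to give the hydroxy ketal F2. Dess–Martin oxidation gives the C11 ketone F3, which can enolise only toward C9. KN(SiMe3)2 and PhNTf2 (THF, −78 °C) give the enol triflate F4. Reduction with Pd(OAc)2, PPh3, Bu3N and HCO2H in DMF at 60 °C (zerovalent palladium, formate as hydride source) gives the alkene ketal F5. Pyridinium p-toluenesulfonate in wet acetone removes the dioxolane and returns the route to 24.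

Step 17. Methylene transfer may show poor facial selectivity at C16, or the ylide may merely enolise the ketone toward C15. The fallback makes the C16–O bond from the equatorial face instead of the C16–C17 bond from the axial face, and sets out from 24. Wittig methylenation (Ph3PCH3Br, KOt-Bu, THF) gives the 16-methylene compound F6. Catalytic OsO4 with N-methylmorpholine N-oxide (acetone/H2O) should dihydroxylate the unhindered 1,1-disubstituted alkene in preference to the shielded trisubstituted C9=C11 bond, the bulky oxidant being expected to approach equatorially and give the 16,17-diol F7 with the C16 hydroxyl equatorial. Acetylation of the primary hydroxyl (Ac2O, pyridine, 0 °C) rejoins the route at 26 and also bypasses step 18.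

Further compounds

F1 | step 12 | spirodienone dibenzyl acetal | O=C1C=C[C@@]2(CC[C@H]3[C@](C)(CO[Si](C)(C)C(C)(C)C)CCC[C@]3(C)[C@H]2C(OCc2ccccc2)OCc2ccccc2)C(OC)=C1
F2 | step 16 | C16 ethylene ketal of 23 (C11 alcohol) | O1CCOC12CC[C@]34CC[C@H]5[C@](C)(CO[Si](C)(C)C(C)(C)C)CCC[C@]5(C)[C@H]3[C@H](O)[C@H]2[C@H]4O[Si](C)(C)C(C)(C)C
F3 | step 16 | C11 ketone C16 ethylene ketal | O1CCOC12CC[C@]34CC[C@H]5[C@](C)(CO[Si](C)(C)C(C)(C)C)CCC[C@]5(C)[C@H]3C(=O)[C@H]2[C@H]4O[Si](C)(C)C(C)(C)C
F4 | step 16 | C9(11)-enol triflate C16 ethylene ketal | O1CCOC12CC[C@]34CC[C@H]5[C@](C)(CO[Si](C)(C)C(C)(C)C)CCC[C@]5(C)C3=C(OS(=O)(=O)C(F)(F)F)[C@H]2[C@H]4O[Si](C)(C)C(C)(C)C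
F5 | step 16 | C9(11)-alkene C16 ethylene ketal | O1CCOC12CC[C@]34CC[C@H]5[C@](C)(CO[Si](C)(C)C(C)(C)C)CCC[C@]5(C)C3=C[C@H]2[C@H]4O[Si](C)(C)C(C)(C)C
F6 | step 17 | 16-methylene compound | C=C1CC[C@]23CC[C@H]4[C@](C)(CO[Si](C)(C)C(C)(C)C)CCC[C@]4(C)C2=C[C@H]1[C@H]3O[Si](C)(C)C(C)(C)C
F7 | step 17 | 16,17-diol (C13,C18 bis-silyl ether) | OC[C@@]1(O)CC[C@]23CC[C@H]4[C@](C)(CO[Si](C)(C)C(C)(C)C)CCC[C@]4(C)C2=C[C@H]1[C@H]3O[Si](C)(C)C(C)(C)C
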